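**Plan**

1. Cembranolide numbering and abbreviations: C1 = ring-fusion CH, C2 = lactone O–CH, C3=C4(Me), C6 (OAc), C7=C8(Me), C10 (OH), C11=C12(Me), C13, C14 (CH2 next to C1); C15 = lactone α-carbon, C16 = lactone C=O, C17 = exocyclic CH2; TBS = tert-butyldimethylsilyl.
2. Enabling feature: in the α-methylene-γ-butyrolactone (ring O–C2–C1–C15–C16), C1 is β to C16=O and allylic to the exocyclic C15=C17 bond, so C17–C15–C1 is the retron of a radical allyl transfer. The 14-membered ring is therefore cut at C1–C14, back to an endocyclic C1=C15 butenolide with PhSO2 on C17 and iodine on C14.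
3. Further cuts: C15–C16 (CO insertion), C1–C2 (alkynylation of a C2 enal), C5–C6 and C9–C10 (propargylation of C6 and C10 enals), the three C(sp2)–CH3 bonds, and the three formyl carbons C10, C6 and C2.
4. Forward: the chain grows linearly from C14 to C2 (propargylation, carboalumination–iodination, formylation, repeated). Alkynylation, trans-hydroalumination–iodination and carbonylative lactonisation then give the butenolide. The 14-membered ring is closed in the penultimate step, and a desilylation ends the route.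
5. Stereochemistry: C10 and C6 come from catalyst-controlled propargylboration, C2 from catalyst-controlled alkynylation, C1 from C2 during ring closure (trans), and all three E-olefins from syn carboalumination.

Key step: step 17

Remark: the facial sense of the three catalyst-controlled additions is assigned by the accepted models ((R)-TRIP gives R carbinols from aryl and alkenyl aldehydes, hence (S)-TRIP here; the ProPhenol sense is less certain). If MTPA ester analysis of 7 or 19 showed the opposite sense, the antipodal catalyst would be used in the same step.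

**Route**

Step 1
Reactants: 1 tert-butyl(but-3-yn-1-yloxy)dimethylsilane
Product: 3 (E)-tert-butyl[(4-iodo-3-methylbut-3-en-1-yl)oxy]dimethylsilane, via alkenyldimethylalane 2 (not isolated)
Conditions: Me3Al (2 equiv), Cp2ZrCl2 (0.25 equiv), CH2Cl2, 0 °C to rt; then I2, THF, −30 to 0 °C
Reagents that add atoms: trimethylaluminium, C[Al](C)C; iodine, II
Why: Zirconium-catalysed carboalumination (Negishi) adds methyl and aluminium syn across the terminal alkyne with aluminium on the terminal carbon, and iodinolysis of the C–Al bond with retention should give the E vinyl iodide that fixes the C11=C12 geometry.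

Step 2
Reactants: 3 (E)-tert-butyl[(4-iodo-3-methylbut-3-en-1-yl)oxy]dimethylsilane
Product: 5 (E)-5-(TBSO)-3-methylpent-2-enal, via alkenyllithium 4 (not isolated)
Conditions: t-BuLi (2.1 equiv), Et2O, −78 °C; then DMF, −78 to 0 °C; H2O
Reagents that add atoms: N,N-dimethylformamide, CN(C)C=O
Why: Iodine–lithium exchange keeps the alkene geometry, and formylation of the alkenyllithium with DMF (Bouveault aldehyde synthesis) should give the E enal whose carbonyl carbon becomes C10.

Step 3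
Reactants: 5 (E)-5-(TBSO)-3-methylpent-2-enal; 6 allenylboronic acid pinacol ester
Product: 7 (4S,5E)-8-(TBSO)-6-methyloct-5-en-1-yn-4-ol
Conditions: (S)-3,3'-bis(2,4,6-triisopropylphenyl)-1,1'-binaphthyl-2,2'-diyl hydrogen phosphate ((S)-TRIP, 5 mol%), 4 Å molecular sieves, toluene, −20 °C; aqueous work-up
Reagents that add atoms: none
Why: Chiral phosphoric acid-catalysed propargylboration (SE2' addition of the allenylboronate through a closed six-membered transition state) should give only the homopropargylic alcohol, the (S)-acid selecting the aldehyde face that leads to the S carbinol at C10.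

Step 4
Reactants: 7 (4S,5E)-8-(TBSO)-6-methyloct-5-en-1-yn-4-ol
Product: 8 (4S,5E)-4,8-bis(TBSO)-6-methyloct-5-en-1-yne
Conditions: TBSCl, imidazole, DMF, rt
Reagents that add atoms: tert-butyldimethylsilyl chloride, CC(C)(C)[Si](C)(C)Cl
Why: Imidazole-promoted silyl ether formation protects the C10 hydroxyl for the rest of the route and leaves the terminal alkyne untouched.

Step 5
Reactants: 8 (4S,5E)-4,8-bis(TBSO)-6-methyloct-5-en-1-yne
Product: 10 (1E,4S,5E)-4,8-bis(TBSO)-1-iodo-2,6-dimethylocta-1,5-diene, via alkenyldimethylalane 9 (not isolated)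
Conditions: Me3Al (2.5 equiv), Cp2ZrCl2 (0.3 equiv), CH2Cl2, 0 °C to rt; then I2, THF, −30 to 0 °C
Reagents that add atoms: trimethylaluminium, C[Al](C)C; iodine, II
Why: In this second Negishi carboalumination–iodinolysis only the terminal alkyne reacts (the trisubstituted alkene and silyl ethers are inert), and syn addition sets the E geometry of C7=C8.

Step 6
Reactants: 10 (1E,4S,5E)-4,8-bis(TBSO)-1-iodo-2,6-dimethylocta-1,5-diene
Product: 12 (2E,5S,6E)-5,9-bis(TBSO)-3,7-dimethylnona-2,6-dienal, via alkenyllithium 11 (not isolated)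
Conditions: t-BuLi (2.1 equiv), Et2O, −78 °C; then DMF, −78 to 0 °C; H2O
Reagents that add atoms: N,N-dimethylformamide, CN(C)C=O
Why: Iodine–lithium exchange with retention followed by DMF formylation (Bouveault aldehyde synthesis) should give the E enal whose carbonyl carbon becomes C6.

Step 7
Reactants: 12 (2E,5S,6E)-5,9-bis(TBSO)-3,7-dimethylnona-2,6-dienal; 6 allenylboronic acid pinacol ester
Product: 13 (4S,5E,8S,9E)-8,12-bis(TBSO)-6,10-dimethyldodeca-5,9-dien-1-yn-4-ol
Conditions: (S)-TRIP (5 mol%), 4 Å molecular sieves, toluene, −20 °C; aqueous work-up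
Reagents that add atoms: none
Why: This is the same catalyst-controlled propargylboration as in step 3; the remote C10 centre should not influence the facial choice, so the (S)-acid sets C6 as S.

Step 8
Reactants: 13 (4S,5E,8S,9E)-8,12-bis(TBSO)-6,10-dimethyldodeca-5,9-dien-1-yn-4-ol
Product: 15 (1E,4S,5E,8S,9E)-8,12-bis(TBSO)-1-iodo-2,6,10-trimethyldodeca-1,5,9-trien-4-ol, via alkoxy-alkenyl bis(dimethylalane) 14 (not isolated)
Conditions: Me3Al (3.5 equiv), Cp2ZrCl2 (0.5 equiv), CH2Cl2, 0 °C to rt; then I2, THF, −30 to 0 °C; aqueous Rochelle salt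
Reagents that add atoms: trimethylaluminium, C[Al](C)C; iodine, II
Why: Negishi carboalumination tolerates the free homopropargylic alcohol as its dimethylaluminium alkoxide, and syn methylalumination followed by iodinolysis with retention sets the E geometry of C3=C4.

Step 9
Reactants: 15 (1E,4S,5E,8S,9E)-8,12-bis(TBSO)-1-iodo-2,6,10-trimethyldodeca-1,5,9-trien-4-ol
Product: 17 (2E,5S,6E,9S,10E)-9,13-bis(TBSO)-5-hydroxy-3,7,11-trimethyltrideca-2,6,10-trienal, via dilithio alkoxide-alkenyllithium 16 (not isolated)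
Conditions: MeLi (1.05 equiv), Et2O, −78 °C; t-BuLi (2.1 equiv), −78 °C; then DMF, −78 to 0 °C; H2O
Reagents that add atoms: N,N-dimethylformamide, CN(C)C=O
Why: Deprotonating the alcohol with MeLi before the iodine–lithium exchange prevents internal protonation of the alkenyllithium, and DMF formylation (Bouveault aldehyde synthesis) should then give the E enal whose carbonyl carbon becomes C2.

Step 10
Reactants: 17 (2E,5S,6E,9S,10E)-9,13-bis(TBSO)-5-hydroxy-3,7,11-trimethyltrideca-2,6,10-trienal; 18 tert-butyldimethyl(prop-2-yn-1-yloxy)silane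
Product: 19 (4S,5E,8S,9E,12S,13E)-1,12,16-tris(TBSO)-6,10,14-trimethylhexadeca-5,9,13-trien-2-yne-4,8-diol
Conditions: (R,R)-ProPhenol (20 mol%), Me2Zn (4 equiv), Ph3PO (40 mol%), toluene, 0 °C; aqueous NH4Cl
Reagents that add atoms: none
Why: Catalytic asymmetric alkynylation (zinc alkynylide addition under the dinuclear zinc–ProPhenol catalyst) is well suited to α,β-unsaturated aldehydes, and the ligand should set the C2 carbinol as S while the remote C6 hydroxyl is carried as a spectator zinc alkoxide.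

Step 11
Reactants: 19 (4S,5E,8S,9E,12S,13E)-1,12,16-tris(TBSO)-6,10,14-trimethylhexadeca-5,9,13-trien-2-yne-4,8-diol
Product: 21 (2Z,4S,5E,8S,9E,12S,13E)-1,12,16-tris(TBSO)-2-iodo-6,10,14-trimethylhexadeca-2,5,9,13-tetraene-4,8-diol, via cyclic sodium alkenylalkoxyaluminate 20 (not isolated)
Conditions: NaAlH2(OCH2CH2OMe)2 (Red-Al, 3.5 equiv), THF, 0 °C; then I2, THF, −78 to −20 °C; aqueous Rochelle salt, Na2S2O3
Reagents that add atoms: iodine, II
Why: Hydroxyl-directed trans-hydroalumination of the propargylic alcohol delivers hydride to C1 and aluminium to C15 within a five-membered alkoxyaluminate, and iodinolysis with retention should give the Z vinyl iodide with the C2 oxygen and iodine cis, as the lactone requires.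

Step 12
Reactants: 21 (2Z,4S,5E,8S,9E,12S,13E)-1,12,16-tris(TBSO)-2-iodo-6,10,14-trimethylhexadeca-2,5,9,13-tetraene-4,8-diol
Product: 22 (5S)-5-[(1E,4S,5E,8S,9E)-8,12-bis(TBSO)-4-hydroxy-2,6,10-trimethyldodeca-1,5,9-trien-1-yl]-3-[(TBSO)methyl]furan-2(5H)-one
Conditions: PdCl2(PPh3)2 (5 mol%), CO (1 atm), powdered K2CO3, THF, 45 °C
Reagents that add atoms: carbon monoxide, [C-]#[O+]
Why: In this carbonylative lactonisation the vinyl iodide adds oxidatively to zerovalent palladium, CO inserts, and the cis C2 hydroxyl captures the acylpalladium, the five-membered closure outrunning any attack by the remote C6 hydroxyl.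

Step 13
Reactants: 22 (5S)-5-[(1E,4S,5E,8S,9E)-8,12-bis(TBSO)-4-hydroxy-2,6,10-trimethyldodeca-1,5,9-trien-1-yl]-3-[(TBSO)methyl]furan-2(5H)-one
Product: 23 (5S)-5-[(1E,4S,5E,8S,9E)-4-acetoxy-8,12-bis(TBSO)-2,6,10-trimethyldodeca-1,5,9-trien-1-yl]-3-[(TBSO)methyl]furan-2(5H)-one
Conditions: Ac2O, pyridine, CH2Cl2, 0 °C to rt
Reagents that add atoms: acetic anhydride, CC(=O)OC(C)=O
Why: The C6 hydroxyl is the only free alcohol, so O-acylation under weakly basic conditions installs the acetate of the target without epimerising the acidic C2–H of the butenolide.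

Step 14
Reactants: 23 (5S)-5-[(1E,4S,5E,8S,9E)-4-acetoxy-8,12-bis(TBSO)-2,6,10-trimethyldodeca-1,5,9-trien-1-yl]-3-[(TBSO)methyl]furan-2(5H)-one
Product: 24 (5S)-5-[(1E,4S,5E,8S,9E)-4-acetoxy-8-(TBSO)-12-hydroxy-2,6,10-trimethyldodeca-1,5,9-trien-1-yl]-3-(hydroxymethyl)furan-2(5H)-one
Conditions: HF·pyridine, pyridine, THF, 0 °C
Reagents that add atoms: none
Why: In this selective desilylation buffered fluoride should cleave the two primary silyl ethers (C14 and C17) much faster than the hindered secondary allylic ether at C10.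

Step 15
Reactants: 24 (5S)-5-[(1E,4S,5E,8S,9E)-4-acetoxy-8-(TBSO)-12-hydroxy-2,6,10-trimethyldodeca-1,5,9-trien-1-yl]-3-(hydroxymethyl)furan-2(5H)-one
Product: 25 (5S)-5-[(1E,4S,5E,8S,9E)-4-acetoxy-8-(TBSO)-12-iodo-2,6,10-trimethyldodeca-1,5,9-trien-1-yl]-3-(iodomethyl)furan-2(5H)-one
Conditions: PPh3, I2, imidazole, CH2Cl2, 0 °C, dark; used without storage
Reagents that add atoms: iodine, II
Why: Appel-type iodination converts both primary alcohols to iodides by SN2 displacement of their alkoxyphosphonium ions and leaves the acetate, silyl ether and lactone untouched.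

Step 16
Reactants: 25 (5S)-5-[(1E,4S,5E,8S,9E)-4-acetoxy-8-(TBSO)-12-iodo-2,6,10-trimethyldodeca-1,5,9-trien-1-yl]-3-(iodomethyl)furan-2(5H)-one
Product: 26 (5S)-5-[(1E,4S,5E,8S,9E)-4-acetoxy-8-(TBSO)-12-iodo-2,6,10-trimethyldodeca-1,5,9-trien-1-yl]-3-[(phenylsulfonyl)methyl]furan-2(5H)-one
Conditions: PhSO2Na (1.05 equiv), DMF, 0 °C
Reagents that add atoms: sodium benzenesulfinate, [Na+].[O-]S(=O)c1ccccc1
Why: Sulfinate is a soft, non-basic nucleophile that should S-alkylate at the allylic iodide C17 by SN2 far faster than at the unactivated primary iodide C14, giving the allyl sulfone without touching the acidic C2–H.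

Step 17
Reactants: 26 (5S)-5-[(1E,4S,5E,8S,9E)-4-acetoxy-8-(TBSO)-12-iodo-2,6,10-trimethyldodeca-1,5,9-trien-1-yl]-3-[(phenylsulfonyl)methyl]furan-2(5H)-one
Product: 27 (1R,2S,3E,6S,7E,10S,11E)-6-acetoxy-10-(TBSO)cembra-3,7,11,15(17)-tetraen-16,2-olide
Conditions: (Bu3Sn)2 (1.5 equiv), hν (sunlamp, Pyrex), benzene (0.5 mM), 80 °C
Reagents that add atoms: none
Why: Proposed new method: photolysis of (Bu3Sn)2 gives Bu3Sn•, which abstracts iodine from C14; the primary radical adds to C1 (the β-carbon of the butenolide), and the tertiary α-lactone radical at C15 expels PhSO2• from C17 by β-scission, which moves the double bond to the exocyclic C15=C17 position, while PhSO2• is captured by (Bu3Sn)2 to regenerate Bu3Sn•. The closest known reaction types are the intermolecular radical allylation of alkyl iodides with 2-(sulfonylmethyl)acrylates under hexabutylditin photolysis and the tin-mediated radical macrocyclisation onto enoates and enones that gives 14-membered rings. The macrocycle closes in the 14-exo-trig mode (C1 inside the new ring, C15 outside it). The C1 stereocentre is controlled by C2: the new C1–C14 bond should form on the butenolide face anti to the C2–C3 bond, as in intermolecular radical additions to 5-substituted butenolides, because syn closure would eclipse these two bonds on the flat five-membered ring; this gives the trans-fused (1R,2S) lactone. The step needs ring closure to outrun intermolecular addition and premature quenching, which is secured by the absence of any hydrogen donor, by high dilution, by the E-olefins C11=C12 and C7=C8 (which make 1,5-hydrogen transfer from C10 and small-ring closures geometrically impossible), and by the fast irreversible loss of the sulfonyl radical.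

Step 18
Reactants: 27 (1R,2S,3E,6S,7E,10S,11E)-6-acetoxy-10-(TBSO)cembra-3,7,11,15(17)-tetraen-16,2-olide
Product: 28 (1R,2S,3E,6S,7E,10S,11E)-6-acetoxy-10-hydroxycembra-3,7,11,15(17)-tetraen-16,2-olide (CNP0168244.1)
Conditions: HF·pyridine, THF, 0 °C to rt
Reagents that add atoms: none
Why: Acidic fluoride desilylation removes the secondary allylic silyl ether under conditions that should neither hydrolyse the acetate nor add to the α-methylene lactone.

**Compound list**

1 | tert-butyl(but-3-yn-1-yloxy)dimethylsilane | C#CCCO[Si](C)(C)C(C)(C)C | starting material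
2 | [(E)-4-(TBSO)-2-methylbut-1-en-1-yl]dimethylalane | C[Al](C)/C=C(\C)CCO[Si](C)(C)C(C)(C)C | intermediate
3 | (E)-tert-butyl[(4-iodo-3-methylbut-3-en-1-yl)oxy]dimethylsilane | I/C=C(\C)CCO[Si](C)(C)C(C)(C)C | intermediate
4 | [(E)-4-(TBSO)-2-methylbut-1-en-1-yl]lithium | [Li]/C=C(\C)CCO[Si](C)(C)C(C)(C)C | intermediate
5 | (E)-5-(TBSO)-3-methylpent-2-enal | O=C/C=C(\C)CCO[Si](C)(C)C(C)(C)C | intermediate
6 | allenylboronic acid pinacol ester (4,4,5,5-tetramethyl-2-(propa-1,2-dien-1-yl)-1,3,2-dioxaborolane) | C=C=CB1OC(C)(C)C(C)(C)O1 | starting material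
7 | (4S,5E)-8-(TBSO)-6-methyloct-5-en-1-yn-4-ol | C#CC[C@H](O)/C=C(\C)CCO[Si](C)(C)C(C)(C)C | intermediate
8 | (4S,5E)-4,8-bis(TBSO)-6-methyloct-5-en-1-yne | C#CC[C@H](O[Si](C)(C)C(C)(C)C)/C=C(\C)CCO[Si](C)(C)C(C)(C)C | intermediate
9 | [(1E,4S,5E)-4,8-bis(TBSO)-2,6-dimethylocta-1,5-dien-1-yl]dimethylalane | C[Al](C)/C=C(\C)C[C@H](O[Si](C)(C)C(C)(C)C)/C=C(\C)CCO[Si](C)(C)C(C)(C)C | intermediate
10 | (1E,4S,5E)-4,8-bis(TBSO)-1-iodo-2,6-dimethylocta-1,5-diene | I/C=C(\C)C[C@H](O[Si](C)(C)C(C)(C)C)/C=C(\C)CCO[Si](C)(C)C(C)(C)C | intermediate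
11 | [(1E,4S,5E)-4,8-bis(TBSO)-2,6-dimethylocta-1,5-dien-1-yl]lithium | [Li]/C=C(\C)C[C@H](O[Si](C)(C)C(C)(C)C)/C=C(\C)CCO[Si](C)(C)C(C)(C)C | intermediate
12 | (2E,5S,6E)-5,9-bis(TBSO)-3,7-dimethylnona-2,6-dienal | O=C/C=C(\C)C[C@H](O[Si](C)(C)C(C)(C)C)/C=C(\C)CCO[Si](C)(C)C(C)(C)C | intermediate
13 | (4S,5E,8S,9E)-8,12-bis(TBSO)-6,10-dimethyldodeca-5,9-dien-1-yn-4-ol | C#CC[C@H](O)/C=C(\C)C[C@H](O[Si](C)(C)C(C)(C)C)/C=C(\C)CCO[Si](C)(C)C(C)(C)C | intermediate
14 | O-dimethylaluminio alkoxide and C1-dimethylalane of the carboaluminated form of 13 | C[Al](C)/C=C(\C)C[C@H](O[Al](C)C)/C=C(\C)C[C@H](O[Si](C)(C)C(C)(C)C)/C=C(\C)CCO[Si](C)(C)C(C)(C)C | intermediate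
15 | (1E,4S,5E,8S,9E)-8,12-bis(TBSO)-1-iodo-2,6,10-trimethyldodeca-1,5,9-trien-4-ol | I/C=C(\C)C[C@H](O)/C=C(\C)C[C@H](O[Si](C)(C)C(C)(C)C)/C=C(\C)CCO[Si](C)(C)C(C)(C)C | intermediate
16 | dilithio derivative of 15 (lithium alkoxide at C4, alkenyllithium at C1) | [Li]/C=C(\C)C[C@H](O[Li])/C=C(\C)C[C@H](O[Si](C)(C)C(C)(C)C)/C=C(\C)CCO[Si](C)(C)C(C)(C)C | intermediate
17 | (2E,5S,6E,9S,10E)-9,13-bis(TBSO)-5-hydroxy-3,7,11-trimethyltrideca-2,6,10-trienal | O=C/C=C(\C)C[C@H](O)/C=C(\C)C[C@H](O[Si](C)(C)C(C)(C)C)/C=C(\C)CCO[Si](C)(C)C(C)(C)C | intermediate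
18 | tert-butyldimethyl(prop-2-yn-1-yloxy)silane | C#CCO[Si](C)(C)C(C)(C)C | starting material
19 | (4S,5E,8S,9E,12S,13E)-1,12,16-tris(TBSO)-6,10,14-trimethylhexadeca-5,9,13-trien-2-yne-4,8-diol | O[C@H](C#CCO[Si](C)(C)C(C)(C)C)/C=C(\C)C[C@H](O)/C=C(\C)C[C@H](O[Si](C)(C)C(C)(C)C)/C=C(\C)CCO[Si](C)(C)C(C)(C)C | intermediate
20 | sodium 2,2-bis(2-methoxyethoxy)-2,5-dihydro-1,2-oxaluminol-2-uide from 19 (O on C2, Al on C15; remote C6 hydroxyl drawn free) | [Na+].COCCO[Al-]1(OCCOC)O[C@H](C=C1CO[Si](C)(C)C(C)(C)C)/C=C(\C)C[C@H](O)/C=C(\C)C[C@H](O[Si](C)(C)C(C)(C)C)/C=C(\C)CCO[Si](C)(C)C(C)(C)C | intermediate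
21 | (2Z,4S,5E,8S,9E,12S,13E)-1,12,16-tris(TBSO)-2-iodo-6,10,14-trimethylhexadeca-2,5,9,13-tetraene-4,8-diol | O[C@H](/C=C(\I)CO[Si](C)(C)C(C)(C)C)/C=C(\C)C[C@H](O)/C=C(\C)C[C@H](O[Si](C)(C)C(C)(C)C)/C=C(\C)CCO[Si](C)(C)C(C)(C)C | intermediate
22 | (5S)-5-[(1E,4S,5E,8S,9E)-8,12-bis(TBSO)-4-hydroxy-2,6,10-trimethyldodeca-1,5,9-trien-1-yl]-3-[(TBSO)methyl]furan-2(5H)-one | O=C1O[C@@H](/C=C(\C)C[C@H](O)/C=C(\C)C[C@H](O[Si](C)(C)C(C)(C)C)/C=C(\C)CCO[Si](C)(C)C(C)(C)C)C=C1CO[Si](C)(C)C(C)(C)C | intermediate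
23 | (5S)-5-[(1E,4S,5E,8S,9E)-4-acetoxy-8,12-bis(TBSO)-2,6,10-trimethyldodeca-1,5,9-trien-1-yl]-3-[(TBSO)methyl]furan-2(5H)-one | O=C1O[C@@H](/C=C(\C)C[C@H](OC(C)=O)/C=C(\C)C[C@H](O[Si](C)(C)C(C)(C)C)/C=C(\C)CCO[Si](C)(C)C(C)(C)C)C=C1CO[Si](C)(C)C(C)(C)C | intermediate
24 | (5S)-5-[(1E,4S,5E,8S,9E)-4-acetoxy-8-(TBSO)-12-hydroxy-2,6,10-trimethyldodeca-1,5,9-trien-1-yl]-3-(hydroxymethyl)furan-2(5H)-one | O=C1O[C@@H](/C=C(\C)C[C@H](OC(C)=O)/C=C(\C)C[C@H](O[Si](C)(C)C(C)(C)C)/C=C(\C)CCO)C=C1CO | intermediate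
25 | (5S)-5-[(1E,4S,5E,8S,9E)-4-acetoxy-8-(TBSO)-12-iodo-2,6,10-trimethyldodeca-1,5,9-trien-1-yl]-3-(iodomethyl)furan-2(5H)-one | O=C1O[C@@H](/C=C(\C)C[C@H](OC(C)=O)/C=C(\C)C[C@H](O[Si](C)(C)C(C)(C)C)/C=C(\C)CCI)C=C1CI | intermediate
26 | (5S)-5-[(1E,4S,5E,8S,9E)-4-acetoxy-8-(TBSO)-12-iodo-2,6,10-trimethyldodeca-1,5,9-trien-1-yl]-3-[(phenylsulfonyl)methyl]furan-2(5H)-one | O=C1O[C@@H](/C=C(\C)C[C@H](OC(C)=O)/C=C(\C)C[C@H](O[Si](C)(C)C(C)(C)C)/C=C(\C)CCI)C=C1CS(=O)(=O)c1ccccc1 | intermediate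
27 | (1R,2S,3E,6S,7E,10S,11E)-6-acetoxy-10-(TBSO)cembra-3,7,11,15(17)-tetraen-16,2-olide (trans-fused α-methylene-γ-butyrolactone on the 14-membered ring) | C=C1C(=O)O[C@H]2/C=C(\C)C[C@H](OC(C)=O)/C=C(\C)C[C@H](O[Si](C)(C)C(C)(C)C)/C=C(\C)CC[C@H]12 | intermediate
28 | (1R,2S,3E,6S,7E,10S,11E)-6-acetoxy-10-hydroxycembra-3,7,11,15(17)-tetraen-16,2-olide (CNP0168244.1) | C=C1C(=O)O[C@H]2/C=C(\C)C[C@H](OC(C)=O)/C=C(\C)C[C@H](O)/C=C(\C)CC[C@H]12 | target

**Step count**

Total steps: 18. Longest linear sequence: 18 steps (1 to 28); the route is fully linear, with 6 and 18 entering as purchased reagents.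

**Steps most likely to fail**

1. Step 17 (proposed new method). The open-chain C14 radical may be intercepted intermolecularly before the slow 14-membered closure, most likely by the α-methylene lactone of product already formed, which is a better radical acceptor than the butenolide. The sulfonyl/ditin chain may also stall at this dilution. Fallback with known chemistry, from 25 back to 27: the allylic iodide of 25 alone is displaced with NaOAc/AcOH in DMF at 0 °C to give (5S)-5-[(1E,4S,5E,8S,9E)-4-acetoxy-8-(TBSO)-12-iodo-2,6,10-trimethyldodeca-1,5,9-trien-1-yl]-3-(acetoxymethyl)furan-2(5H)-one F1. Reductive radical macrocyclisation (Bu3SnH by syringe pump, AIBN, benzene, 80 °C, 1 mM; Giese-type 14-exo addition anti to C2–C3) then gives the saturated lactone (1R,2R,3E,6S,7E,10S,11E)-6,17-diacetoxy-10-(TBSO)cembra-3,7,11-trien-16,2-olide F2 as a mixture at C15. This product is not a radical acceptor. Elimination of acetic acid with DBU in CH2Cl2 unveils the exocyclic methylene and returns 27.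

2. Step 10. The free C6 hydroxyl, present as a zinc alkoxide, may engage the dinuclear zinc catalyst, so that the addition stalls or loses facial control at C2. Fallback from 15 back to 19, bypassing 17: tert-butyldimethyl(prop-2-yn-1-yloxy)silane 18 is lithiated (n-BuLi, THF, −78 °C) and acylated with N-methoxy-N-methylcarbamoyl chloride to give N-methoxy-N-methyl-4-(TBSO)but-2-ynamide F3. The dilithio species 16, generated from 15 as in step 9, is acylated with F3 to give (5E,8S,9E,12S,13E)-1,12,16-tris(TBSO)-8-hydroxy-6,10,14-trimethylhexadeca-5,9,13-trien-2-yn-4-one F4. Midland reduction of this alkynyl ketone with (S)-Alpine-Borane (from (−)-α-pinene; the alkynyl group acts as the small substituent) should give the S carbinol 19.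

3. Step 11. The alkenylaluminate may lose silanolate from C17 by β-elimination to give an allene, or may be protonated before iodination, so that the vinyl iodide is not formed cleanly. Fallback from 19 back to 21: hydroxyl-directed trans-hydrosilylation with benzyldimethylsilane and [Cp*Ru(MeCN)3]PF6 (CH2Cl2, 0 °C) places silicon on C15, distal to the C2 hydroxyl, to give (2Z,4S,5E,8S,9E,12S,13E)-2-[benzyl(dimethyl)silyl]-1,12,16-tris(TBSO)-6,10,14-trimethylhexadeca-2,5,9,13-tetraene-4,8-diol F5. Iododesilylation with retention (N-iodosuccinimide, 2,6-lutidine, hexafluoroisopropanol, 0 °C) returns 21.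

**Further compounds**

F1 | step 17 | (5S)-5-[(1E,4S,5E,8S,9E)-4-acetoxy-8-(TBSO)-12-iodo-2,6,10-trimethyldodeca-1,5,9-trien-1-yl]-3-(acetoxymethyl)furan-2(5H)-one | O=C1O[C@@H](/C=C(\C)C[C@H](OC(C)=O)/C=C(\C)C[C@H](O[Si](C)(C)C(C)(C)C)/C=C(\C)CCI)C=C1COC(C)=O
F2 | step 17 | (1R,2R,3E,6S,7E,10S,11E)-6,17-diacetoxy-10-(TBSO)cembra-3,7,11-trien-16,2-olide (C15 unspecified) | CC(=O)OCC1C(=O)O[C@H]2/C=C(\C)C[C@H](OC(C)=O)/C=C(\C)C[C@H](O[Si](C)(C)C(C)(C)C)/C=C(\C)CC[C@H]12
F3 | step 10 | N-methoxy-N-methyl-4-(TBSO)but-2-ynamide | CON(C)C(=O)C#CCO[Si](C)(C)C(C)(C)C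
F4 | step 10 | (5E,8S,9E,12S,13E)-1,12,16-tris(TBSO)-8-hydroxy-6,10,14-trimethylhexadeca-5,9,13-trien-2-yn-4-one | O=C(C#CCO[Si](C)(C)C(C)(C)C)/C=C(\C)C[C@H](O)/C=C(\C)C[C@H](O[Si](C)(C)C(C)(C)C)/C=C(\C)CCO[Si](C)(C)C(C)(C)C
F5 | step 11 | (2Z,4S,5E,8S,9E,12S,13E)-2-[benzyl(dimethyl)silyl]-1,12,16-tris(TBSO)-6,10,14-trimethylhexadeca-2,5,9,13-tetraene-4,8-diol | O[C@H](/C=C(\[Si](C)(C)Cc1ccccc1)CO[Si](C)(C)C(C)(C)C)/C=C(\C)C[C@H](O)/C=C(\C)C[C@H](O[Si](C)(C)C(C)(C)C)/C=C(\C)CCO[Si](C)(C)C(C)(C)C
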